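**Plan**

The target is two acacetin units joined C6–C8''. Unit 1 is the flavone bonded through C6 and unit 2 is the one bonded through C8''.
Enabling feature: in ring A of unit 1 the biaryl carbon C6 is flanked by the hydroxylated C5 and C7 and faces C8a across the ring. The run C5–C6–C7–C8 is therefore a 2-aryl acetoacetate (ester carbon = C5, methyl carbon = C8). The remainder (O1, C2, C3, C4, C4a, C8a; ring C) is a 2-aryl-4-pyranone with a free CH=CH edge.
Cuts, in order: C4a–C5 and C8–C8a (ring A of unit 1), C6–C7 (acetyl), C6–C8'' (by then only an aryl–CH2 bond), C8''–I. The pyranone is cut at C2–C3 and O1–C8a.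
Forward: ring C of unit 1 is made first as the pyranone. Unit 2 enters complete as acacetin, because iodination reaches C8 of a 5,7-dialkoxyflavone directly and a finished flavone exposes no acetal or electron-rich triether to Me3SiOTf and DDQ. It receives the four-carbon chain at C8'', ring A of unit 1 closes last, and hydrogenolysis ends the route.
Stereochemistry: the target has no stereocentre, the sp3 centres met on the way are erased on aromatisation, and the hindered C6–C8'' axis forms without control.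

Key step: step 6

Assumption: the SMILES carries no descriptor for the C6–C8'' axis, so the racemate is taken as the target.

**Step 1**
Reactants: 1 (E)-4-methoxybut-3-en-2-one; 2 4-methoxybenzoyl chloride
Product: 4 2-(4-methoxyphenyl)-4H-pyran-4-one, via methoxyvinyl diketone 3 (not isolated)
Conditions: 1 (2 equiv), LiN(SiMe3)2 (2 equiv), THF, −78 °C; 2 (1 equiv), −78 °C; aq NH4Cl; crude 3, CF3CO2H (cat.), toluene, 25 °C
Reagents that add atoms: none
Why: C-acylation of the kinetic lithium enolate of the vinylogous ester by the aroyl chloride (crossed Claisen type, the second equivalent of enolate taking up the acidic proton of 3), followed by acid-catalysed 6-endo-trig addition–elimination of the enol oxygen on the beta-methoxy enone with loss of methanol, is an established gamma-pyrone synthesis and leaves the carbon next to oxygen unsubstituted.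

**Step 2**
Reactants: 5 acacetin (5,7-dihydroxy-2-(4-methoxyphenyl)-4H-chromen-4-one)
Product: 6 5,7-bis(benzyloxy)-2-(4-methoxyphenyl)-4H-chromen-4-one
Conditions: BnBr (3 equiv), K2CO3 (4 equiv), DMF, 70 °C
Reagents that add atoms: benzyl bromide, BrCc1ccccc1
Why: Williamson ether synthesis, run warm in DMF with excess carbonate because the 5-hydroxyl is hydrogen-bonded to the C4 carbonyl and reacts only after the 7-hydroxyl.

**Step 3**
Reactants: 6 5,7-bis(benzyloxy)-2-(4-methoxyphenyl)-4H-chromen-4-one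
Product: 7 5,7-bis(benzyloxy)-8-iodo-2-(4-methoxyphenyl)-4H-chromen-4-one
Conditions: N-iodosuccinimide (1.05 equiv), CF3CO2H (0.3 equiv), CH2Cl2–MeCN, 0 → 25 °C, dark
Reagents that add atoms: N-iodosuccinimide, O=C1CCC(=O)N1I
Why: Electrophilic aromatic iodination of fully O-alkylated 5,7-dioxygenated flavones goes to C8, a preference reinforced here because C6 is walled in by two benzyloxy groups while C3 and ring B are deactivated by conjugation with the pyranone carbonyl.

**Step 4**
Reactants: 7 5,7-bis(benzyloxy)-8-iodo-2-(4-methoxyphenyl)-4H-chromen-4-one; 8 methyl bromoacetate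
Product: 10 methyl 2-[5,7-bis(benzyloxy)-2-(4-methoxyphenyl)-4-oxo-4H-chromen-8-yl]acetate, via Reformatsky reagent 9 (not isolated)
Conditions: 8 (3 equiv), Zn dust (Me3SiCl-activated), THF, 40 °C; then 7, Pd2(dba)3 (2.5 mol %), XPhos (10 mol %), THF, 65 °C
Reagents that add atoms: none
Why: Negishi-type palladium-catalysed arylation of a Reformatsky reagent, in which the bulky electron-rich biaryl phosphine keeps a monoligated zerovalent palladium species active enough for the di-ortho-substituted iodide and the mild zinc enolate leaves the vinylogous-ester carbonyl of the flavone alone.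

**Step 5**
Reactants: 10 methyl 2-[5,7-bis(benzyloxy)-2-(4-methoxyphenyl)-4-oxo-4H-chromen-8-yl]acetate; 11 acetyl chloride
Product: 12 methyl 2-[5,7-bis(benzyloxy)-2-(4-methoxyphenyl)-4-oxo-4H-chromen-8-yl]-3-oxobutanoate (racemic, enolisable)
Conditions: LiN(SiMe3)2 (2.2 equiv), THF, −78 °C; 11 (1.1 equiv), −78 → −30 °C; aq NH4Cl
Reagents that add atoms: none
Why: Crossed Claisen C-acylation of the lithium ester enolate with an acid chloride, the second equivalent of amide base trapping the more acidic beta-keto ester as its enolate so that neither proton exchange nor diacylation intervenes; the new centre is racemic and enolisable and is lost in step 6.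

**Step 6**
Reactants: 12 methyl 2-[5,7-bis(benzyloxy)-2-(4-methoxyphenyl)-4-oxo-4H-chromen-8-yl]-3-oxobutanoate; 4 2-(4-methoxyphenyl)-4H-pyran-4-one
Product: 17 6-[5,7-bis(benzyloxy)-2-(4-methoxyphenyl)-4-oxo-4H-chromen-8-yl]-5,7-dihydroxy-2-(4-methoxyphenyl)-4H-chromen-4-one, via bis(silyl enol ether) 13 (not isolated), via silyloxypyrylium triflate 14 (not isolated), via 2H-pyran adduct 15 (not isolated), via pyranonyl keto ester 16 (not isolated)
Conditions: 12, Et3N (2.5 equiv), Me3SiOTf (3.5 equiv, kept in excess over the amine), CH2Cl2, 0 → 20 °C; 14 [from 4 (1.3 equiv), Me3SiOTf (1.4 equiv), CH2Cl2, 20 °C], −78 → 0 °C; DDQ (1.1 equiv), −40 → 0 °C; aq NaHCO3 wash, CH2Cl2 → THF (crude 16, unpurified); KOt-Bu (3.5 equiv), 0 → 25 °C; 1 M HCl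
Reagents that add atoms: none
Why: Proposed new method: Me3SiOTf/Et3N converts 12 into the 1,3-bis(silyloxy)diene 13, whose terminal CH2 (future C8) attacks the 4-silyloxypyrylium ion 14 at its only unsubstituted oxygen-bound carbon (future C8a) in a vinylogous Mukaiyama–Michael addition, giving the 4-silyloxy-2H-pyran 15. DDQ is added while the flask still holds no base and abstracts the C8a hydride of 15 (alpha to O1 and allylic), so that the C4a–C8a unsaturation is installed before ring closure and the aromatic pyranone 16 replaces the only intermediate from which O1 could leave by beta-elimination or electrocyclic opening; closing the ring with base first would let the cyclised 8,8a-dihydro triketone aromatise by expelling O1 instead of by oxidation, and would also expose the free 5,7-diol to DDQ. KOt-Bu then removes a C8 proton of 16, the charge is relayed through C8a to C4a, and C4a attacks the methyl ester carbon (C5) in a 6-(enolexo)-exo-trig Claisen closure of ring A, after which loss of methoxide and tautomerisation give the 5,7-diol directly. The closest known reaction types are the Me3SiOTf-mediated conjugate addition of 1,3-bis(silyloxy)dienes to chromones, DDQ reoxidation of silyl enol ethers to enones, Michael–Claisen routes to cyclohexane-1,3-diones and the strong-base Claisen cyclisation of 3,5,7-triketo esters to acylphloroglucinols, but the sequence has not been run across the CH=CH edge of a monocyclic 4-pyranone. No stereocentre is kept, since C8a of 15 and C6 of 12 and 16 all become sp2, and the C6–C8'' axis arises racemic. The step needs attack at the CH terminus of 14 (secured by the 4-methoxyphenyl group that blocks the other terminus, just as it blocks C2'' of the silylated spectator flavone), reaction of 13 through its terminal and not its aryl-bearing central carbon (secured by full substitution there), and an unbroken O1–C8a bond so that O1 ends para to C6 (secured by oxidation before base and by a non-nucleophilic base, while the competing aldol of C6 onto C4 would need a bridgehead alkene as long as ring C stays closed).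

**Step 7**
Reactants: 17 6-[5,7-bis(benzyloxy)-2-(4-methoxyphenyl)-4-oxo-4H-chromen-8-yl]-5,7-dihydroxy-2-(4-methoxyphenyl)-4H-chromen-4-one
Product: 18 8-[5,7-dihydroxy-2-(4-methoxyphenyl)-4-oxo-4H-chromen-6-yl]-5,7-dihydroxy-2-(4-methoxyphenyl)-4H-chromen-4-one (CNP0226117.0, racemic axis)
Conditions: H2 (1 atm), 10% Pd/C, THF–MeOH, 25 °C
Reagents that add atoms: none
Why: Catalytic hydrogenolysis of aryl benzyl ethers, which at one atmosphere leaves the aryl methyl ethers and the conjugated C2=C3 bonds of both flavones untouched.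

**Compound list**

1 | (E)-4-methoxybut-3-en-2-one | CO/C=C/C(C)=O | starting material
2 | 4-methoxybenzoyl chloride | COc1ccc(cc1)C(Cl)=O | starting material
3 | (E)-5-methoxy-1-(4-methoxyphenyl)pent-4-ene-1,3-dione | COc1ccc(cc1)C(=O)CC(=O)/C=C/OC | intermediate
4 | 2-(4-methoxyphenyl)-4H-pyran-4-one | COc1ccc(cc1)-c1cc(=O)cco1 | intermediate
5 | acacetin, 5,7-dihydroxy-2-(4-methoxyphenyl)-4H-chromen-4-one | COc1ccc(cc1)-c1cc(=O)c2c(O)cc(O)cc2o1 | starting material
6 | 5,7-bis(benzyloxy)-2-(4-methoxyphenyl)-4H-chromen-4-one | COc1ccc(cc1)-c1cc(=O)c2c(OCc3ccccc3)cc(OCc3ccccc3)cc2o1 | intermediate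
7 | 5,7-bis(benzyloxy)-8-iodo-2-(4-methoxyphenyl)-4H-chromen-4-one | COc1ccc(cc1)-c1cc(=O)c2c(OCc3ccccc3)cc(OCc3ccccc3)c(I)c2o1 | intermediate
8 | methyl bromoacetate | COC(=O)CBr | starting material
9 | bromo(2-methoxy-2-oxoethyl)zinc | COC(=O)C[Zn]Br | intermediate
10 | methyl 2-[5,7-bis(benzyloxy)-2-(4-methoxyphenyl)-4-oxo-4H-chromen-8-yl]acetate | COC(=O)Cc1c(OCc2ccccc2)cc(OCc2ccccc2)c2c(=O)cc(-c3ccc(OC)cc3)oc12 | intermediate
11 | acetyl chloride | CC(Cl)=O | starting material
12 | methyl 2-[5,7-bis(benzyloxy)-2-(4-methoxyphenyl)-4-oxo-4H-chromen-8-yl]-3-oxobutanoate (racemic) | COC(=O)C(C(C)=O)c1c(OCc2ccccc2)cc(OCc2ccccc2)c2c(=O)cc(-c3ccc(OC)cc3)oc12 | intermediate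
13 | 5,7-bis(benzyloxy)-8-[1-methoxy-1,3-bis(trimethylsilyloxy)buta-1,3-dien-2-yl]-2-(4-methoxyphenyl)-4H-chromen-4-one | COC(O[Si](C)(C)C)=C(C(=C)O[Si](C)(C)C)c1c(OCc2ccccc2)cc(OCc2ccccc2)c2c(=O)cc(-c3ccc(OC)cc3)oc12 | intermediate
14 | 2-(4-methoxyphenyl)-4-(trimethylsilyloxy)pyrylium trifluoromethanesulfonate | COc1ccc(cc1)-c1cc(O[Si](C)(C)C)cc[o+]1.[O-]S(=O)(=O)C(F)(F)F | intermediate
15 | methyl 2-[5,7-bis(benzyloxy)-2-(4-methoxyphenyl)-4-oxo-4H-chromen-8-yl]-4-[6-(4-methoxyphenyl)-4-(trimethylsilyloxy)-2H-pyran-2-yl]-3-(trimethylsilyloxy)but-2-enoate (racemic) | COC(=O)C(c1c(OCc2ccccc2)cc(OCc2ccccc2)c2c(=O)cc(-c3ccc(OC)cc3)oc12)=C(O[Si](C)(C)C)CC1C=C(O[Si](C)(C)C)C=C(O1)c1ccc(OC)cc1 | intermediate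
16 | methyl 2-[5,7-bis(benzyloxy)-2-(4-methoxyphenyl)-4-oxo-4H-chromen-8-yl]-4-[6-(4-methoxyphenyl)-4-oxo-4H-pyran-2-yl]-3-oxobutanoate (racemic) | COC(=O)C(c1c(OCc2ccccc2)cc(OCc2ccccc2)c2c(=O)cc(-c3ccc(OC)cc3)oc12)C(=O)Cc1cc(=O)cc(o1)-c1ccc(OC)cc1 | intermediate
17 | 6-[5,7-bis(benzyloxy)-2-(4-methoxyphenyl)-4-oxo-4H-chromen-8-yl]-5,7-dihydroxy-2-(4-methoxyphenyl)-4H-chromen-4-one | COc1ccc(cc1)-c1cc(=O)c2c(O)c(c(O)cc2o1)-c1c(OCc2ccccc2)cc(OCc2ccccc2)c2c(=O)cc(-c3ccc(OC)cc3)oc12 | intermediate
18 | 8-[5,7-dihydroxy-2-(4-methoxyphenyl)-4-oxo-4H-chromen-6-yl]-5,7-dihydroxy-2-(4-methoxyphenyl)-4H-chromen-4-one | COc1ccc(-c2cc(=O)c3c(O)c(-c4c(O)cc(O)c5c(=O)cc(-c6ccc(OC)cc6)oc45)c(O)cc3o2)cc1 | target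

**Step count and risks**

Total step count: 7. Longest linear sequence: 6 (5 → 6 → 7 → 10 → 12 → 17 → 18).

Most likely to fail, first: step 6. Three things may go wrong.
- The crowded diene 13 may add too slowly to the pyrylium ion, so that silyl exchange and hydrolysis merely return 12 and 4.
- The 2H-pyran 15 may open electrocyclically before the hydride is abstracted.
- The doubly enolised keto ester 16 may resist closure or lose its acyl chain by retro-Claisen cleavage.

The fallback uses known cross-coupling chemistry. It sets out from 5 and 7 and rejoins the route at 18. Acacetin 5 is benzylated at O7 only (BnBr, 1 equiv, K2CO3, acetone, reflux) to 7-O-benzylacacetin F1. This is iodinated ortho to the free, chelated 5-hydroxyl (BnMe3NICl2, CaCO3, CH2Cl2–MeOH) to the 6-iodide F2, then benzylated at O5 (BnBr, K2CO3, DMF) to 5,7-bis(benzyloxy)-6-iodo-4'-methoxyflavone F3. Iodide 7 is taken by Miyaura borylation (B2pin2, PdCl2(dppf), KOAc, dioxane, 90 °C) to the 8-pinacolboronate F4. Suzuki–Miyaura coupling of F3 and F4 (Pd(OAc)2, SPhos, K3PO4, toluene–water, 100 °C) should give the tetrabenzyl biflavone F5, and the hydrogenolysis conditions of step 7 convert it into 18.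

Second: step 4. Oxidative addition and transmetalation at the electron-rich, di-ortho-substituted iodide may be slower than protodeiodination by the zinc reagent. The fallback replaces enolate arylation by allylation and oxidative degradation. It sets out from 7 and rejoins at 10. Stille coupling with allyltributylstannane (Pd(PPh3)4, toluene, 100 °C) gives the 8-allylflavone F6. Lemieux–Johnson cleavage (OsO4 cat., NaIO4, 2,6-lutidine, dioxane–water) gives the arylacetaldehyde F7. Pinnick oxidation (NaClO2, NaH2PO4, 2-methyl-2-butene, t-BuOH–water) gives the arylacetic acid F8, and MeI/K2CO3 in DMF gives 10.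

Third: step 5. The hindered enolate may be acylated on oxygen, or the product may be deacetylated on work-up. The fallback replaces acylation by aldol addition and oxidation. It sets out from 10 and rejoins at 12. The lithium enolate of 10 (LiN(SiMe3)2, THF, −78 °C) is added to acetaldehyde to give the beta-hydroxy ester F9 as a mixture of diastereomers. Dess–Martin periodinane in CH2Cl2 then oxidises it to 12.

**Further compounds**

F1 | step 6 | 7-(benzyloxy)-5-hydroxy-2-(4-methoxyphenyl)-4H-chromen-4-one | COc1ccc(cc1)-c1cc(=O)c2c(O)cc(OCc3ccccc3)cc2o1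
F2 | step 6 | 7-(benzyloxy)-5-hydroxy-6-iodo-2-(4-methoxyphenyl)-4H-chromen-4-one | COc1ccc(cc1)-c1cc(=O)c2c(O)c(I)c(OCc3ccccc3)cc2o1
F3 | step 6 | 5,7-bis(benzyloxy)-6-iodo-2-(4-methoxyphenyl)-4H-chromen-4-one | COc1ccc(cc1)-c1cc(=O)c2c(OCc3ccccc3)c(I)c(OCc3ccccc3)cc2o1
F4 | step 6 | 5,7-bis(benzyloxy)-2-(4-methoxyphenyl)-8-(4,4,5,5-tetramethyl-1,3,2-dioxaborolan-2-yl)-4H-chromen-4-one | COc1ccc(cc1)-c1cc(=O)c2c(OCc3ccccc3)cc(OCc3ccccc3)c(B3OC(C)(C)C(C)(C)O3)c2o1
F5 | step 6 | 5,7-bis(benzyloxy)-6-[5,7-bis(benzyloxy)-2-(4-methoxyphenyl)-4-oxo-4H-chromen-8-yl]-2-(4-methoxyphenyl)-4H-chromen-4-one | COc1ccc(cc1)-c1cc(=O)c2c(OCc3ccccc3)c(c(OCc3ccccc3)cc2o1)-c1c(OCc2ccccc2)cc(OCc2ccccc2)c2c(=O)cc(-c3ccc(OC)cc3)oc12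
F6 | step 4 | 8-allyl-5,7-bis(benzyloxy)-2-(4-methoxyphenyl)-4H-chromen-4-one | C=CCc1c(OCc2ccccc2)cc(OCc2ccccc2)c2c(=O)cc(-c3ccc(OC)cc3)oc12
F7 | step 4 | 2-[5,7-bis(benzyloxy)-2-(4-methoxyphenyl)-4-oxo-4H-chromen-8-yl]acetaldehyde | O=CCc1c(OCc2ccccc2)cc(OCc2ccccc2)c2c(=O)cc(-c3ccc(OC)cc3)oc12
F8 | step 4 | 2-[5,7-bis(benzyloxy)-2-(4-methoxyphenyl)-4-oxo-4H-chromen-8-yl]acetic acid | OC(=O)Cc1c(OCc2ccccc2)cc(OCc2ccccc2)c2c(=O)cc(-c3ccc(OC)cc3)oc12
F9 | step 5 | methyl 2-[5,7-bis(benzyloxy)-2-(4-methoxyphenyl)-4-oxo-4H-chromen-8-yl]-3-hydroxybutanoate (mixture of diastereomers) | COC(=O)C(C(C)O)c1c(OCc2ccccc2)cc(OCc2ccccc2)c2c(=O)cc(-c3ccc(OC)cc3)oc12
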